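## Retrosynthetic overview
1. The target comes from its 7‑O‑MOM ether. That ether comes from a racemic 2‑aryl‑2‑(iodomethyl)benzofuran‑3(2H)‑one by a radical 1,2‑acyl shift (5→6 ring expansion), and C2–H is set by a chiral H‑atom donor.
2. The iodide comes from 6‑MOMO‑7‑prenylbenzofuran‑3(2H)‑one, 6‑bromo‑2,2‑dimethylchromane and CH2I2 (one‑pot α‑arylation and C‑alkylation).
3. The benzofuranone comes from resorcinol by two directed ortho‑metalations (prenyl, then chloroacetyl) and a 5‑exo‑tet O‑alkylation.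
4. The bromochromane comes from 4‑bromophenol and isoprene.
5. Ring order: chromane ring, then furanone ring, then furanone expanded to the pyranone (flavanone C ring).

Assumption: the sense of induction of the new thiol catalyst must be found by experiment. Whichever form gives the 2S product is used.

## Route

Step 1
Reactants: 1 4‑bromophenol; 2 isoprene
Product: 4 6‑bromo‑2,2‑dimethylchromane, via 4‑bromo‑2‑prenylphenol 3 (not isolated)
Conditions: isoprene (1.5 equiv), AgOTf (5 mol %), ClCH2CH2Cl, 40 °C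
Reagents that add atoms: none
Why: Acid‑catalysed Friedel–Crafts ortho‑prenylation (para position blocked by Br) is followed by Markovnikov intramolecular hydroalkoxylation through the tertiary cation, which closes the chromane.

Step 2
Reactants: 5 resorcinol
Product: 6 1,3‑bis(methoxymethoxy)benzene
Conditions: NaH (2.4 equiv), MOMCl (2.4 equiv), DMF, 0 °C → rt
Reagents that add atoms: chloromethyl methyl ether (MOMCl), COCCl
Why: Williamson‑type acetalisation of both phenoxides installs groups that serve as protection and as ortho‑directing groups.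

Step 3
Reactants: 6 1,3‑bis(methoxymethoxy)benzene; 7 prenyl bromide
Product: 9 1,3‑bis(methoxymethoxy)‑2‑(3‑methylbut‑2‑en‑1‑yl)benzene, via 2‑lithio‑1,3‑bis(methoxymethoxy)benzene 8 (not isolated)
Conditions: n‑BuLi (1.1 equiv), THF, 0 °C → rt; CuBr·SMe2 (10 mol %), 7, –78 °C → rt
Reagents that add atoms: none
Why: Directed ortho‑metalation takes the C–H flanked by both OMOM groups, and the aryl metal is allylated SN2 by the primary bromide.

Step 4
Reactants: 9 1,3‑bis(methoxymethoxy)‑2‑prenylbenzene; 10 2‑chloro‑N‑methoxy‑N‑methylacetamide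
Product: 12 1‑[2,4‑bis(methoxymethoxy)‑3‑prenylphenyl]‑2‑chloroethan‑1‑one, via 4‑lithio‑1,3‑bis(methoxymethoxy)‑2‑prenylbenzene 11 (not isolated)
Conditions: s‑BuLi (1.1 equiv), TMEDA, THF, –78 °C; 10 (1.2 equiv), –78 °C; AcOH quench
Reagents that add atoms: none
Why: In this second directed ortho‑metalation C4 and C6 are equivalent, and OMOM‑complexed lithiation at –78 °C beats removal of the benzylic/allylic H (held near the ring plane by two ortho groups), after which the Weinreb ketone synthesis stops cleanly at the α‑chloroketone.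

Step 5
Reactants: 12 1‑[2,4‑bis(methoxymethoxy)‑3‑prenylphenyl]‑2‑chloroethan‑1‑one
Product: 14 6‑(methoxymethoxy)‑7‑prenylbenzofuran‑3(2H)‑one, via 2‑chloro‑1‑(2‑hydroxyaryl)ethanone 13 (not isolated)
Conditions: TsOH·H2O (10 mol %), MeOH, 0 °C → rt (monitored); then NaOAc (3 equiv), 60 °C
Reagents that add atoms: none
Why: The MOM group ortho to the ketone is the more labile acetal (twisted between two ortho groups, and the freed phenol is H‑bonded to C=O), and the phenol then closes by 5‑exo‑tet intramolecular Williamson O‑alkylation.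

Step 6
Reactants: 14 6‑(methoxymethoxy)‑7‑prenylbenzofuran‑3(2H)‑one; 4 6‑bromo‑2,2‑dimethylchromane; 15 diiodomethane
Product: 17 rac‑2‑(2,2‑dimethylchroman‑6‑yl)‑2‑(iodomethyl)‑6‑(methoxymethoxy)‑7‑prenylbenzofuran‑3(2H)‑one, via 2‑arylbenzofuranone 16 (not isolated)
Conditions: Pd2(dba)3 (1.5 mol %), XPhos (6 mol %), NaOt‑Bu (2.3 equiv), THF, 65 °C, Ar; then 0 °C, CH2I2 (4 equiv) → rt
Reagents that add atoms: none
Why: Buchwald–Hartwig ketone α‑arylation stops at mono‑arylation because 16 rests as its stabilised sodium enolate, which soft CH2I2 then C‑alkylates (the classical way to Dowd–Beckwith substrates), giving a racemic quaternary centre that step 7 erases.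

Step 7
Reactants: 17 rac‑2‑aryl‑2‑(iodomethyl)benzofuranone
Product: 18 (2S)‑2‑(2,2‑dimethylchroman‑6‑yl)‑7‑(methoxymethoxy)‑8‑prenylchroman‑4‑one
Conditions: 4CzIPN (2 mol %), 1‑[3,5‑bis(trifluoromethyl)phenyl]‑3‑(2'‑sulfanyl‑1,1'‑binaphthalen‑2‑yl)urea (2 mol %, antipode giving the 2S flavanone), Et3N (3 equiv), PhCF3/MeCN 9:1 (0.02 M), 456 nm LED, 25 °C, Ar
Reagents that add atoms: none
Why: Proposed new method: this is an enantioconvergent Dowd–Beckwith ring expansion in which the α‑aminoalkyl radical made from Et3N by the photocatalyst abstracts iodine from either enantiomer of 17, the primary radical adds 3‑exo to the adjacent C3=O (its C–CH2• bond stands perpendicular to the flat furanone), and the cyclopropyloxy radical opens to the far more stable benzylic, O‑substituted radical (net 1,2‑acyl shift, 5→6 ring, estimated about 20 kcal/mol downhill and over 100 times faster than the competing neophyl‑type aryl shift), which erases the old stereocentre; the planar C2 radical can take H only from the weak S–H bond of the aryl thiol (amine C–H bonds are too strong, so no racemic background), whose urea binds C4=O and delivers H to the Re face to set 2S, the thiol is held at 0.4 mM so that the acyl shift (estimated about 10^5–10^6 s^-1) outruns premature reduction, and the thiyl radical is returned by the reduced photocatalyst plus the ammonium proton; the closest known reaction types are the Bu3SnH‑mediated Dowd–Beckwith expansion of α‑halomethyl β‑keto esters, amine‑based halogen‑atom‑transfer dehalogenation with thiol co‑catalysts, and enantioselective H‑atom transfer from homochiral thiols to prochiral benzylic radicals, whereas their combination, the benzofuranone‑to‑flavanone substrate class and this thiol are new.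

Step 8
Reactants: 18 (2S)‑7‑O‑MOM flavanone
Product: 19 euchrenone a17, (2S)‑2‑(2,2‑dimethylchroman‑6‑yl)‑7‑hydroxy‑8‑prenylchroman‑4‑one
Conditions: 2 M HCl, MeOH, 40 °C, 2 h
Reagents that add atoms: none
Why: Acid‑catalysed acetal methanolysis under conditions in common use for MOM‑protected prenylflavanones is too mild to cyclise the o‑prenylphenol, and with no base present there is no retro‑oxa‑Michael, so C2 stays S.

## Compound list
1 | 4‑bromophenol | Oc1ccc(Br)cc1 | starting material
2 | isoprene | C=CC(C)=C | starting material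
3 | 4‑bromo‑2‑(3‑methylbut‑2‑en‑1‑yl)phenol | CC(C)=CCc1cc(Br)ccc1O | intermediate
4 | 6‑bromo‑2,2‑dimethylchromane | CC1(C)CCc2cc(Br)ccc2O1 | intermediate
5 | resorcinol | Oc1cccc(O)c1 | starting material
6 | 1,3‑bis(methoxymethoxy)benzene | COCOc1cccc(OCOC)c1 | intermediate
7 | prenyl bromide (1‑bromo‑3‑methylbut‑2‑ene) | CC(C)=CCBr | starting material
8 | [2,6‑bis(methoxymethoxy)phenyl]lithium | [Li]c1c(OCOC)cccc1OCOC | intermediate
9 | 1,3‑bis(methoxymethoxy)‑2‑(3‑methylbut‑2‑en‑1‑yl)benzene | COCOc1cccc(OCOC)c1CC=C(C)C | intermediate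
10 | 2‑chloro‑N‑methoxy‑N‑methylacetamide | CON(C)C(=O)CCl | starting material
11 | [2,4‑bis(methoxymethoxy)‑3‑(3‑methylbut‑2‑en‑1‑yl)phenyl]lithium | [Li]c1ccc(OCOC)c(CC=C(C)C)c1OCOC | intermediate
12 | 1‑[2,4‑bis(methoxymethoxy)‑3‑(3‑methylbut‑2‑en‑1‑yl)phenyl]‑2‑chloroethan‑1‑one | COCOc1ccc(C(=O)CCl)c(OCOC)c1CC=C(C)C | intermediate
13 | 2‑chloro‑1‑[2‑hydroxy‑4‑(methoxymethoxy)‑3‑(3‑methylbut‑2‑en‑1‑yl)phenyl]ethan‑1‑one | COCOc1ccc(C(=O)CCl)c(O)c1CC=C(C)C | intermediate
14 | 6‑(methoxymethoxy)‑7‑(3‑methylbut‑2‑en‑1‑yl)benzofuran‑3(2H)‑one | COCOc1ccc2c(c1CC=C(C)C)OCC2=O | intermediate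
15 | diiodomethane | ICI | starting material
16 | rac‑2‑(2,2‑dimethylchroman‑6‑yl)‑6‑(methoxymethoxy)‑7‑prenylbenzofuran‑3(2H)‑one (present in the flask as its sodium enolate) | COCOc1ccc2c(c1CC=C(C)C)OC(c1ccc3c(c1)CCC(C)(C)O3)C2=O | intermediate
17 | rac‑2‑(2,2‑dimethylchroman‑6‑yl)‑2‑(iodomethyl)‑6‑(methoxymethoxy)‑7‑prenylbenzofuran‑3(2H)‑one | COCOc1ccc2c(c1CC=C(C)C)OC(CI)(c1ccc3c(c1)CCC(C)(C)O3)C2=O | intermediate
18 | (2S)‑2‑(2,2‑dimethylchroman‑6‑yl)‑7‑(methoxymethoxy)‑8‑prenylchroman‑4‑one | COCOc1ccc2c(c1CC=C(C)C)O[C@H](c1ccc3c(c1)CCC(C)(C)O3)CC2=O | intermediate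
19 | euchrenone a17, (2S) | CC(C)=CCc1c(O)ccc2c1O[C@H](c1ccc3c(c1)CCC(C)(C)O3)CC2=O | target

## Step count and risks
Total steps: 8, with each one‑pot operation counted once. Longest linear sequence: 7 (5 → 19, steps 2–8).

**Step 7 (new method).**
- Risks are insufficient ee, premature reduction of the primary radical to the 2‑methylbenzofuranone, and thiyl chemistry at the prenyl group.
- The fallback uses known chemistry. It sets out from 9 and 4 and comes back at 18.
- Compound 9 is lithiated as in step 4 and acylated with N‑methoxy‑N‑methylacetamide to give 1‑[2,4‑bis(methoxymethoxy)‑3‑prenylphenyl]ethan‑1‑one F1.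
- The ortho MOM group is cleaved (TsOH, MeOH) to give 1‑[2‑hydroxy‑4‑(methoxymethoxy)‑3‑prenylphenyl]ethan‑1‑one F2.
- Condensation with DMF‑DMA (toluene, 95 °C) gives the (E)‑enaminone F3, which closes in AcOH at 60 °C to 7‑(methoxymethoxy)‑8‑prenyl‑4H‑chromen‑4‑one F4.
- In parallel, 4 is converted (n‑BuLi, then B(Oi‑Pr)3, then H3O+) into (2,2‑dimethylchroman‑6‑yl)boronic acid F5.
- A Rh(I)/chiral diphosphine Hayashi–Miyaura asymmetric 1,4‑addition of F5 to F4, with the ligand antipode chosen for 2S, gives 18.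

**Step 6 (one‑pot arylation and iodomethylation).**
- Risks are O‑ instead of C‑alkylation of the benzofuran‑3‑olate and air oxidation of 16.
- The fallback sets out from 16 and comes back at 17.
- The arylation alone is run, quenched with AcOH, and 16 is isolated under argon.
- Compound 16 is hydroxymethylated with aqueous formaldehyde and catalytic K2CO3 in THF. O‑attack is reversible, so only the C‑aldol accumulates. This gives rac‑2‑(2,2‑dimethylchroman‑6‑yl)‑2‑(hydroxymethyl)‑6‑(methoxymethoxy)‑7‑prenylbenzofuran‑3(2H)‑one F6.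
- Appel iodination of F6 (I2, PPh3, imidazole, toluene, 80 °C) gives 17.

**Step 5 (selective MOM cleavage and ring closure).**
- Risks are loss of both MOM groups and self‑condensation of 14.
- The fallback sets out from 12 and comes back at 14.
- Both acetals are removed on purpose (2 M HCl, MeOH, 40 °C) to give 2‑chloro‑1‑(2,4‑dihydroxy‑3‑prenylphenyl)ethan‑1‑one F7.
- NaOAc in MeOH closes F7 to 6‑hydroxy‑7‑prenylbenzofuran‑3(2H)‑one F8.
- The single remaining phenol of F8 is re‑protected with MOMCl and i‑Pr2NEt in CH2Cl2 to give 14.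

## Further compounds
F1 | step 7 | 1‑[2,4‑bis(methoxymethoxy)‑3‑(3‑methylbut‑2‑en‑1‑yl)phenyl]ethan‑1‑one | COCOc1ccc(C(C)=O)c(OCOC)c1CC=C(C)C
F2 | step 7 | 1‑[2‑hydroxy‑4‑(methoxymethoxy)‑3‑(3‑methylbut‑2‑en‑1‑yl)phenyl]ethan‑1‑one | COCOc1ccc(C(C)=O)c(O)c1CC=C(C)C
F3 | step 7 | (E)‑3‑(dimethylamino)‑1‑[2‑hydroxy‑4‑(methoxymethoxy)‑3‑(3‑methylbut‑2‑en‑1‑yl)phenyl]prop‑2‑en‑1‑one | COCOc1ccc(C(=O)/C=C/N(C)C)c(O)c1CC=C(C)C
F4 | step 7 | 7‑(methoxymethoxy)‑8‑(3‑methylbut‑2‑en‑1‑yl)‑4H‑chromen‑4‑one | COCOc1ccc2c(=O)ccoc2c1CC=C(C)C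
F5 | step 7 | (2,2‑dimethylchroman‑6‑yl)boronic acid | CC1(C)CCc2cc(B(O)O)ccc2O1
F6 | step 6 | rac‑2‑(2,2‑dimethylchroman‑6‑yl)‑2‑(hydroxymethyl)‑6‑(methoxymethoxy)‑7‑prenylbenzofuran‑3(2H)‑one | COCOc1ccc2c(c1CC=C(C)C)OC(CO)(c1ccc3c(c1)CCC(C)(C)O3)C2=O
F7 | step 5 | 2‑chloro‑1‑[2,4‑dihydroxy‑3‑(3‑methylbut‑2‑en‑1‑yl)phenyl]ethan‑1‑one | CC(C)=CCc1c(O)ccc(C(=O)CCl)c1O
F8 | step 5 | 6‑hydroxy‑7‑(3‑methylbut‑2‑en‑1‑yl)benzofuran‑3(2H)‑one | CC(C)=CCc1c(O)ccc2c1OCC2=O
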